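**Plan**

- Cuts, in retrosynthetic order: (a) the furan ring, at C3–C1' and C2–O(C2'), giving a 2-(pyrrolidin-1-yl)chromone (rings A, C, E) and 2,2-dimethylchroman-5,8-dione (rings B, F). (b) C2 of ring C, from CS2. (c) The C8–prenyl bond. (d) Ring E, the dimethylpyran on O–C5/C6, contracted to a 2-isopropenyl-2,3-dihydrofuran. (e) That ring, cut to an o-iodophenol and isoprene.
- Forward order: ring A is bought. A five-membered O-ring is annulated on it and expanded to the six-membered ring E. Saturation with debenzylation follows, then the C8 prenyl group, then ring C. Rings B and F are made separately as a quinone. The last step joins both halves and closes the furan ring.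
- Enabling feature: the ring E oxygen sits on C5, ortho to C4a, which carries the acyl carbon C4. It is therefore a vinylogous carboxylate oxygen that can leave and return reversibly. Beside it are the benzylic CH2 on C6, which supplies a β-hydrogen, and the carbon that becomes the tertiary CMe2 end of an aryl-conjugated allyl unit. That carbon is the only place where this oxygen can close again.
- Ring B carries its OH para to the furan oxygen. This is the pattern a 1,4-benzoquinone leaves after C-attack and O-closure, so the union is redox-neutral and no oxidant meets the prenyl group.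
- Stereochemistry: the target has no stereocentre. The only one on the way (C2 of the dihydrofuran, racemic) is erased in the ring expansion.

Key step: step 4

Remark: chroman or benzofuran numbering is used for bicyclic compounds and flavonoid numbering (O1, C2–C8a, primed for ring B) for later ones. Ring E is O–C(CH3)2–CH2–CH2 running from the oxygen on C5 to C6. Ring F is the same bridge from the oxygen on C4' to C3'.

**Step 1**
Reactants: 1 1-(2,4,6-trihydroxyphenyl)ethanone
Product: 2 1-[4-(benzyloxy)-2,6-dihydroxyphenyl]ethanone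
Conditions: BnBr (1.0 equiv), K2CO3 (1.1 equiv), acetone, reflux
Reagents that add atoms: benzyl bromide BrCc1ccccc1
Why: Williamson etherification, in which the 4-OH is the only hydroxyl not hydrogen-bonded to the acetyl group and is the most acidic, so one equivalent of base and halide should alkylate it first.

**Step 2**
Reactants: 2 1-[4-(benzyloxy)-2,6-dihydroxyphenyl]ethanone
Product: 3 1-[4-(benzyloxy)-2,6-dihydroxy-3-iodophenyl]ethanone
Conditions: NIS (1.0 equiv), CH2Cl2–MeCN, 0 °C
Reagents that add atoms: N-iodosuccinimide O=C1CCC(=O)N1I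
Why: Electrophilic aromatic iodination of a phloroglucinol ring whose two free carbons are related by symmetry, so mono-iodination can give only one isomer.

**Step 3**
Reactants: 3 1-[4-(benzyloxy)-2,6-dihydroxy-3-iodophenyl]ethanone
Product: 4 (±)-1-[4-(benzyloxy)-6-hydroxy-2-(prop-1-en-2-yl)-2,3-dihydro-1-benzofuran-7-yl]ethanone
Conditions: isoprene (5 equiv), Pd(OAc)2 (5 mol %), Na2CO3, n-Bu4NCl, DMF, 80 °C, sealed tube
Reagents that add atoms: isoprene C=CC(C)=C
Why: Larock heteroannulation of a 1,3-diene by an o-iodophenol, in which the arylpalladium species adds to the unsubstituted vinyl terminus of isoprene and the allyl unit is closed 5-exo by the neighbouring free phenoxide (the other flank is benzylated), the new C2 stereocentre forming without control as a racemate.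

**Step 4**
Reactants: 4 (±)-1-[4-(benzyloxy)-6-hydroxy-2-(prop-1-en-2-yl)-2,3-dihydro-1-benzofuran-7-yl]ethanone
Product: 6 1-[5-(benzyloxy)-7-hydroxy-2,2-dimethyl-2H-chromen-8-yl]ethanone, via dienylphenol 5 (not isolated)
Conditions: Pd2(dba)3 (2.5 mol %), DPEphos (6 mol %), PhCO2H (20 mol %), toluene, 100 °C, argon
Reagents that add atoms: none
Why: Proposed new method: zerovalent palladium should ionise the allylic C2–O bond of the dihydrofuran (the leaving group is a phenoxide ortho to the acetyl group, a vinylogous carboxylate), β-hydride elimination of a benzylic hydrogen gives dienylphenol 5 and a palladium hydride, re-addition of the hydride to the terminal CH2 gives the 1-aryl-3,3-dimethylallyl complex, and the same phenoxide attacks its tertiary terminus. The closest known reaction types are Tsuji–Trost ionisation of allyl aryl ethers, palladium-catalysed elimination of allylic esters to 1,3-dienes, hydroalkoxylation of 1,3-dienes through palladium hydrides, phenoxide attack at the tertiary end of 1,1-dimethylallyl complexes and the allylic etherification that gives 2H-chromenes, and only their union in one isomerisation is new. The new ring closes 6-endo-trig after η3–η1–η3 isomerisation of the allyl unit, attack at the benzylic terminus being excluded because it would give a four-membered ring, so the former exocyclic isopropenyl carbon enters the ring as CMe2 and the O-ring grows from five to six atoms. No stereocentre is formed and that of 4 is erased. The step needs closure on the oxygen ortho to the acetyl group and not on the para oxygen, which the benzyl ether secures, and it needs a thermodynamic sink, which is 6 because every other allylic ether on the way (4 itself or the seven-membered ether from attack at the primary allyl terminus) can ionise again while only 6 has its alkene conjugated with ring A. Alkene migration into the five-membered ring would require palladium on a tertiary carbon and should be slow, and any free 5 should also close to 6 under the benzoic acid present.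

**Step 5**
Reactants: 6 1-[5-(benzyloxy)-7-hydroxy-2,2-dimethyl-2H-chromen-8-yl]ethanone
Product: 7 1-(5,7-dihydroxy-2,2-dimethyl-3,4-dihydro-2H-chromen-8-yl)ethanone
Conditions: H2 (1 atm), Pd/C (10 %), EtOAc–EtOH, rt
Reagents that add atoms: none
Why: Heterogeneous catalytic hydrogenation saturates the cis-disubstituted chromene alkene and hydrogenolyses the benzyl ether in one operation, while the hydrogen-bonded electron-rich aryl ketone should stay untouched.

**Step 6**
Reactants: 7 1-(5,7-dihydroxy-2,2-dimethyl-3,4-dihydro-2H-chromen-8-yl)ethanone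
Product: 8 1-[5,7-dihydroxy-2,2-dimethyl-6-(3-methylbut-2-en-1-yl)-3,4-dihydro-2H-chromen-8-yl]ethanone
Conditions: prenyl bromide (1.0 equiv), KOH, MeOH–H2O, 0 °C to rt
Reagents that add atoms: 1-bromo-3-methylbut-2-ene CC(C)=CCBr
Why: C-Alkylation of an acylphloroglucinol phenoxide in protic medium, where C6 is the only free ring carbon, lies between two oxygen-bearing carbons, and solvation of the phenoxide oxygens favours attack through carbon on the allylic bromide.

**Step 7**
Reactants: 8 1-[5,7-dihydroxy-2,2-dimethyl-6-(3-methylbut-2-en-1-yl)-3,4-dihydro-2H-chromen-8-yl]ethanone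
Product: 10 4,7-dihydroxy-8-(3-methylbut-2-en-1-yl)-2H-chromene-2-thione with ring E on O–C5/C6, via dithioacid 9 (not isolated)
Conditions: LiN(SiMe3)2 (4.2 equiv), THF, −78 to −10 °C; CS2 (3 equiv), to rt; cold 1 M HCl
Reagents that add atoms: carbon disulfide S=C=S
Why: Polyanion formation lets the ketone enolate carbon add to CS2, and on acidification dithioacid 9 is closed with loss of H2S by the only hydroxyl ortho to the acyl group, which is the known conversion of o-hydroxyacetophenones into 4-hydroxychromene-2-thiones under conditions harmless to the prenyl group.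

**Step 8**
Reactants: 10 4,7-dihydroxy-8-(3-methylbut-2-en-1-yl)-2H-chromene-2-thione with ring E on O–C5/C6
Product: 11 7-hydroxy-2-(methylsulfanyl)-8-(3-methylbut-2-en-1-yl)-4H-chromen-4-one with ring E on O–C5/C6
Conditions: MeI (1.05 equiv), K2CO3 (1.0 equiv), acetone, rt
Reagents that add atoms: iodomethane CI
Why: Chemoselective S-alkylation, since the enol-thione unit is by far the most acidic site and one equivalent of base gives the soft thiolate, which should be methylated ahead of the 7-OH.

**Step 9**
Reactants: 11 7-hydroxy-2-(methylsulfanyl)-8-(3-methylbut-2-en-1-yl)-4H-chromen-4-one with ring E on O–C5/C6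
Product: 12 7-hydroxy-8-(3-methylbut-2-en-1-yl)-2-(pyrrolidin-1-yl)-4H-chromen-4-one with ring E on O–C5/C6
Conditions: pyrrolidine (5 equiv), EtOH, reflux
Reagents that add atoms: pyrrolidine C1CCNC1
Why: Addition–elimination at C2 of a 2-(alkylsulfanyl)chromone by a secondary amine with loss of methanethiol is a known entry to 2-aminochromones, and any transient opening of ring C would close again to the same product.

**Step 10**
Reactants: 13 2,5-dimethoxyphenol
Product: 15 5,8-dimethoxy-2,2-dimethyl-2H-chromene, via quinone methide 14 (not isolated)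
Conditions: 3-methylbut-2-enal (1.5 equiv), PhB(OH)2 (1.0 equiv), AcOH, toluene, reflux, Dean–Stark trap
Reagents that add atoms: 3-methylbut-2-enal CC(C)=CC=O
Why: Phenylboronic acid-templated ortho-condensation of a phenol with an enal gives o-quinone methide 14, which closes by oxa-6π electrocyclisation, and C6 is the only free ortho carbon of 13, so one regioisomer is possible.

**Step 11**
Reactants: 15 5,8-dimethoxy-2,2-dimethyl-2H-chromene
Product: 16 5,8-dimethoxy-2,2-dimethyl-3,4-dihydro-2H-chromene
Conditions: H2 (1 atm), Pd/C (10 %), EtOAc, rt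
Reagents that add atoms: none
Why: Heterogeneous hydrogenation of the cis-alkene of a 2,2-dimethylchromene, with nothing else in 15 reducible under these conditions.

**Step 12**
Reactants: 16 5,8-dimethoxy-2,2-dimethyl-3,4-dihydro-2H-chromene
Product: 17 2,2-dimethyl-3,4-dihydro-2H-chromene-5,8-dione
Conditions: (NH4)2Ce(NO3)6 (2.2 equiv), MeCN–H2O, 0 °C
Reagents that add atoms: water O
Why: Oxidative demethylation of a 1,4-dimethoxyarene to the p-quinone, in which the two para methoxy groups leave as methanol, water supplies the carbonyl oxygens and the chroman oxygen stays as a vinylogous ester oxygen.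

**Step 13**
Reactants: 12 7-hydroxy-8-(3-methylbut-2-en-1-yl)-2-(pyrrolidin-1-yl)-4H-chromen-4-one with ring E on O–C5/C6; 17 2,2-dimethyl-3,4-dihydro-2H-chromene-5,8-dione
Product: 19 target CNP0081329.0 (7,5'-dihydroxy-8-prenylcoumaronochromone with ring E on O–C5/C6 and ring F on O–C4'/C3'), via hydroquinone adduct 18 (not isolated)
Conditions: 12 (1.0 equiv), 17 (1.1 equiv), glacial AcOH, argon, 25 °C then 70 °C
Reagents that add atoms: none
Why: Proposed new method: the 2-aminochromone is a tertiary push–pull enaminone whose C3 (the only free nucleophilic carbon, ring A being fully substituted) should add to the acid-activated quinone at its C6, the carbon β to the C8 carbonyl (the C5 carbonyl is deactivated as a vinylogous ester by the ring oxygen), tautomerisation gives hydroquinone 18, and its C5 hydroxyl, now ortho to the new bond, adds 5-exo-trig to C2 (the β-carbon of the fixed C4 enone, hence closure to the coumaronochromone and not to the isomeric coumestan skeleton) and expels protonated pyrrolidine in a redox-neutral sequence that spares prenyl group and free phenols; the closest known reaction type is the Nenitzescu-type synthesis of 3-acyl-5-hydroxybenzofurans from tertiary enaminones or ketene aminals and 1,4-benzoquinones in acetic acid.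

**Compound list**

1 | 1-(2,4,6-trihydroxyphenyl)ethanone | CC(=O)c1c(O)cc(O)cc1O | starting material
2 | 1-[4-(benzyloxy)-2,6-dihydroxyphenyl]ethanone | CC(=O)c1c(O)cc(OCc2ccccc2)cc1O | intermediate
3 | 1-[4-(benzyloxy)-2,6-dihydroxy-3-iodophenyl]ethanone | CC(=O)c1c(O)cc(OCc2ccccc2)c(I)c1O | intermediate
4 | (±)-1-[4-(benzyloxy)-6-hydroxy-2-(prop-1-en-2-yl)-2,3-dihydro-1-benzofuran-7-yl]ethanone (racemate) | CC(=O)c1c(O)cc(OCc2ccccc2)c2c1OC(C(C)=C)C2 | intermediate
5 | 1-{4-(benzyloxy)-2,6-dihydroxy-3-[(1E)-3-methylbuta-1,3-dien-1-yl]phenyl}ethanone | CC(=O)c1c(O)cc(OCc2ccccc2)c(/C=C/C(C)=C)c1O | intermediate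
6 | 1-[5-(benzyloxy)-7-hydroxy-2,2-dimethyl-2H-chromen-8-yl]ethanone | CC(=O)c1c(O)cc(OCc2ccccc2)c2c1OC(C)(C)C=C2 | intermediate
7 | 1-(5,7-dihydroxy-2,2-dimethyl-3,4-dihydro-2H-chromen-8-yl)ethanone | CC(=O)c1c(O)cc(O)c2c1OC(C)(C)CC2 | intermediate
8 | 1-[5,7-dihydroxy-2,2-dimethyl-6-(3-methylbut-2-en-1-yl)-3,4-dihydro-2H-chromen-8-yl]ethanone | CC(=O)c1c(O)c(CC=C(C)C)c(O)c2c1OC(C)(C)CC2 | intermediate
9 | 3-[5,7-dihydroxy-2,2-dimethyl-6-(3-methylbut-2-en-1-yl)-3,4-dihydro-2H-chromen-8-yl]-3-oxopropanedithioic acid | SC(=S)CC(=O)c1c(O)c(CC=C(C)C)c(O)c2c1OC(C)(C)CC2 | intermediate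
10 | 4,7-dihydroxy-8-(3-methylbut-2-en-1-yl)-2H-chromene-2-thione with ring E on O–C5/C6 | CC(C)=CCc1c(O)c2c(c3c(O)cc(=S)oc13)OC(C)(C)CC2 | intermediate
11 | 7-hydroxy-2-(methylsulfanyl)-8-(3-methylbut-2-en-1-yl)-4H-chromen-4-one with ring E on O–C5/C6 | CC(C)=CCc1c(O)c2c(c3c(=O)cc(SC)oc13)OC(C)(C)CC2 | intermediate
12 | 7-hydroxy-8-(3-methylbut-2-en-1-yl)-2-(pyrrolidin-1-yl)-4H-chromen-4-one with ring E on O–C5/C6 | CC(C)=CCc1c(O)c2c(c3c(=O)cc(N4CCCC4)oc13)OC(C)(C)CC2 | intermediate
13 | 2,5-dimethoxyphenol | COc1ccc(OC)c(O)c1 | starting material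
14 | 3,6-dimethoxy-2-(3-methylbut-2-en-1-ylidene)cyclohexa-3,5-dien-1-one | COC1=CC=C(OC)C(=O)C1=CC=C(C)C | intermediate
15 | 5,8-dimethoxy-2,2-dimethyl-2H-chromene | COc1ccc(OC)c2c1C=CC(C)(C)O2 | intermediate
16 | 5,8-dimethoxy-2,2-dimethyl-3,4-dihydro-2H-chromene | COc1ccc(OC)c2c1CCC(C)(C)O2 | intermediate
17 | 2,2-dimethyl-3,4-dihydro-2H-chromene-5,8-dione | O=C1C=CC(=O)C2=C1CCC(C)(C)O2 | intermediate
18 | 3-(5,8-dihydroxy-2,2-dimethyl-3,4-dihydro-2H-chromen-6-yl) derivative of 12 | CC(C)=CCc1c(O)c2c(c3c(=O)c(-c4cc(O)c5OC(C)(C)CCc5c4O)c(N4CCCC4)oc13)OC(C)(C)CC2 | intermediate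
19 | CNP0081329.0 (7,5'-dihydroxy-8-prenylcoumaronochromone with ring E on O–C5/C6 and ring F on O–C4'/C3') | CC(C)=CCc1c(O)c2c(c3c(=O)c4c(oc13)oc1c3c(c(O)cc14)OC(C)(C)CC3)OC(C)(C)CC2 | target

Total step count: 13. Longest linear sequence: 10 (steps 1–9 and 13).

**Steps most likely to fail**

**Step 4.**
- The palladium hydride may drop out of the cycle, so that the ring-opened diene accumulates and oligomerises.
- The alkene may instead migrate into the five-membered ring with aromatisation to a benzofuran.
- Fallback (sets out from 3, comes back at 6): Heck reaction of 3 with 2-methylbut-3-en-2-ol (Pd(OAc)2, P(o-tol)3, Et3N, MeCN, 80 °C) should give 1-{4-(benzyloxy)-2,6-dihydroxy-3-[(1E)-3-hydroxy-3-methylbut-1-en-1-yl]phenyl}ethanone F1. Pyridinium p-toluenesulfonate in warm toluene then ionises the tertiary allylic alcohol, and the free ortho hydroxyl closes chromene 6 directly. The five-membered stage is given up.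

**Step 13.**
- The enaminone carbon may attack the other free quinone carbon.
- Electron transfer between adduct and unreacted quinone may stall the closure.
- Expulsion of the amine may be too slow.
- Fallback (sets out from 17 and 12, comes back at 18 and so at 19), quinone half:
  - Na2S2O4 reduces 17 to 2,2-dimethyl-3,4-dihydro-2H-chromene-5,8-diol F2.
  - MOMCl and i-Pr2NEt give 5,8-bis(methoxymethoxy)-2,2-dimethyl-3,4-dihydro-2H-chromene F3.
  - NBS in MeCN brominates C6 (para to the ring oxygen and ortho to the C5 ether) to 6-bromo-5,8-bis(methoxymethoxy)-2,2-dimethyl-3,4-dihydro-2H-chromene F4.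
  - n-BuLi, then B(OiPr)3 and mild aqueous work-up give [5,8-bis(methoxymethoxy)-2,2-dimethyl-3,4-dihydro-2H-chromen-6-yl]boronic acid F5.
- Chromone half and union:
  - 12 is iodinated at the enaminone carbon C3 with one equivalent of NIS at −20 °C to the 3-iodo derivative of 12 F6.
  - Suzuki–Miyaura coupling (Pd(PPh3)4, K2CO3, dioxane–water, 80 °C) joins both to the bis(methoxymethyl) ether of 18 F7.
  - HCl in MeOH at 40 °C removes both acetals to deliver 18, which the same acid closes to 19.

**Step 6.**
- O-Alkylation of the free phenoxide and a second, dearomatising alkylation at C6 may compete with mono-C-prenylation.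
- Fallback (sets out from 7, comes back at 8):
  - The non-chelated 5-OH is etherified with 3-chloro-3-methylbut-1-yne (CuCl2 cat., DBU, MeCN, 0 °C) to 1-{7-hydroxy-2,2-dimethyl-5-[(2-methylbut-3-yn-2-yl)oxy]-3,4-dihydro-2H-chromen-8-yl}ethanone F8.
  - Semihydrogenation (H2, Pd/CaCO3 poisoned with Pb(OAc)2, quinoline) gives 1-{7-hydroxy-2,2-dimethyl-5-[(2-methylbut-3-en-2-yl)oxy]-3,4-dihydro-2H-chromen-8-yl}ethanone F9.
  - Heating in N,N-diethylaniline at 120 °C triggers the aromatic Claisen rearrangement to the only free ortho carbon, which gives 8.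

**Further compounds**

F1 | step 4 | 1-{4-(benzyloxy)-2,6-dihydroxy-3-[(1E)-3-hydroxy-3-methylbut-1-en-1-yl]phenyl}ethanone | CC(=O)c1c(O)cc(OCc2ccccc2)c(/C=C/C(C)(C)O)c1O
F2 | step 13 | 2,2-dimethyl-3,4-dihydro-2H-chromene-5,8-diol | Oc1ccc(O)c2c1CCC(C)(C)O2
F3 | step 13 | 5,8-bis(methoxymethoxy)-2,2-dimethyl-3,4-dihydro-2H-chromene | COCOc1ccc(OCOC)c2c1CCC(C)(C)O2
F4 | step 13 | 6-bromo-5,8-bis(methoxymethoxy)-2,2-dimethyl-3,4-dihydro-2H-chromene | COCOc1c(Br)cc(OCOC)c2c1CCC(C)(C)O2
F5 | step 13 | [5,8-bis(methoxymethoxy)-2,2-dimethyl-3,4-dihydro-2H-chromen-6-yl]boronic acid | COCOc1c(B(O)O)cc(OCOC)c2c1CCC(C)(C)O2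
F6 | step 13 | 3-iodo derivative of 12 | CC(C)=CCc1c(O)c2c(c3c(=O)c(I)c(N4CCCC4)oc13)OC(C)(C)CC2
F7 | step 13 | bis(methoxymethyl) ether of 18 | CC(C)=CCc1c(O)c2c(c3c(=O)c(-c4cc(OCOC)c5OC(C)(C)CCc5c4OCOC)c(N4CCCC4)oc13)OC(C)(C)CC2
F8 | step 6 | 1-{7-hydroxy-2,2-dimethyl-5-[(2-methylbut-3-yn-2-yl)oxy]-3,4-dihydro-2H-chromen-8-yl}ethanone | CC(=O)c1c(O)cc(OC(C)(C)C#C)c2c1OC(C)(C)CC2
F9 | step 6 | 1-{7-hydroxy-2,2-dimethyl-5-[(2-methylbut-3-en-2-yl)oxy]-3,4-dihydro-2H-chromen-8-yl}ethanone | CC(=O)c1c(O)cc(OC(C)(C)C=C)c2c1OC(C)(C)CC2
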